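**Retrosynthetic overview** (locants follow the naphthalen-2-one names: C1 = quaternary carbon bearing CH2O, C2 = ketone, C4a=C8a = ring-fusion alkene, C5 = quaternary carbon bearing the side chain, C6 = CHMe, C8 = carbinol)
1. Butenolide: B-alkyl Suzuki coupling of a C5-vinyl group with 4-bromofuranone in the last step; the C8 carbinol comes from CBS reduction of a ring-B enone.
2. Ring B: catalyst-controlled Diels–Alder reaction of a ring-A 2-ethoxydiene with tiglaldehyde (bonds C4a–C5 and C6–C7), then DDQ oxidation to the C4a=C8a enone.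
3. C1 quaternary centre and the diene together: a new enantioselective deconjugative α-hydroxymethylation of an achiral dienone.
4. The dienone comes from 2-methylcyclohexane-1,3-dione by enol triflation and Stille coupling.
5. Ring order: ring A (bought as the dione), then ring B (cycloaddition), then the butenolide (attached preformed).

Assumption: both antipodes of the chiral catalysts are purchasable, and the new step 3 is taken to give the S alcohol with the cinchonidine-derived salt (the pseudo-enantiomeric cinchonine-derived salt is used if the sense is opposite).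

Step 1
Reactants: 1 2-methylcyclohexane-1,3-dione
Product: 2 2-methyl-3-oxocyclohex-1-en-1-yl trifluoromethanesulfonate
Conditions: Tf2O, pyridine, CH2Cl2, −78 → 0 °C
Reagents that add atoms: trifluoromethanesulfonic anhydride, O=S(=O)(OS(=O)(=O)C(F)(F)F)C(F)(F)F
Why: O-sulfonylation of the enol tautomer of the cyclic 1,3-dione (enol triflate formation) gives the vinylogous acyl triflate; no stereocentre is involved.

Step 2
Reactants: 2 2-methyl-3-oxocyclohex-1-en-1-yl trifluoromethanesulfonate; 3 tributyl(1-ethoxyethenyl)stannane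
Product: 4 3-(1-ethoxyethenyl)-2-methylcyclohex-2-en-1-one
Conditions: Pd(PPh3)4 (5 mol %), LiCl, THF, 65 °C; non-acidic work-up
Reagents that add atoms: none
Why: Stille coupling of an electron-poor alkenyl triflate with the 1-ethoxyvinyl stannane is standard, and the enol ether survives because no acid is used.

Step 3
Reactants: 4 3-(1-ethoxyethenyl)-2-methylcyclohex-2-en-1-one
Product: 5 (2S)-3-(1-ethoxyethenyl)-2-(hydroxymethyl)-2-methylcyclohex-3-en-1-one
Conditions: 37 % aq. CH2O (1.5 equiv), urea–ammonium salt Q1 (N-benzyl-9-deoxy-9-epi-{3-[3,5-bis(trifluoromethyl)phenyl]ureido}cinchonidinium bromide, 10 mol %), 50 % aq. KOH, toluene, −20 °C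
Reagents that add atoms: formaldehyde, C=O
Why: Proposed new method: catalytic enantioselective deconjugative α-hydroxymethylation, in which interfacial hydroxide removes a γ-proton (ring C4–H) of 4 to give the through-conjugated dienolate as a tight ion pair with the chiral ammonium ion while the urea N–H bonds hold formaldehyde, so that C–C bond formation at the α-carbon (largest HOMO coefficient) on one enantiotopic face sets the quaternary centre (S, the first stereocentre) and leaves the ring alkene conjugated with the ethoxyvinyl group as a 2-ethoxy-1,3-diene; the closest known reaction types are the racemic KOt-Bu-mediated deconjugative α-alkylation of 2-methylcyclohex-2-enones and asymmetric phase-transfer α-alkylation and hydroxymethylation of cyclic ketones and β-keto esters.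

Step 4
Reactants: 6 3-(4-hydroxyphenyl)propanoic acid
Product: 8 3-[4-(tert-butyldimethylsilyloxy)phenyl]propanoic acid, via bis-silylated acid 7 (not isolated)
Conditions: TBSCl (2.5 equiv), imidazole, DMF, rt; then AcOH/THF/H2O, rt
Reagents that add atoms: tert-butyldimethylsilyl chloride, CC(C)(C)[Si](C)(C)Cl
Why: Silylation of phenol and acid followed by selective hydrolysis of the labile silyl ester leaves the aryl silyl ether (standard protection).

Step 5
Reactants: 5 (2S)-3-(1-ethoxyethenyl)-2-(hydroxymethyl)-2-methylcyclohex-3-en-1-one; 8 3-[4-(tert-butyldimethylsilyloxy)phenyl]propanoic acid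
Product: 9 [(1S)-2-(1-ethoxyethenyl)-1-methyl-6-oxocyclohex-2-en-1-yl]methyl 3-[4-(tert-butyldimethylsilyloxy)phenyl]propanoate
Conditions: DIC, DMAP, CH2Cl2, 0 °C → rt
Reagents that add atoms: none
Why: Steglich esterification acylates the neopentyl primary alcohol under DMAP-buffered conditions that keep the acid-sensitive ethoxydiene intact; the quaternary centre has no α-hydrogen and cannot epimerise.

Step 6
Reactants: 9 [(1S)-2-(1-ethoxyethenyl)-1-methyl-6-oxocyclohex-2-en-1-yl]methyl 3-[4-(tert-butyldimethylsilyloxy)phenyl]propanoate; 10 (E)-2-methylbut-2-enal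
Product: 11 [(1S,4aRS,5R,6S)-8-ethoxy-5-formyl-1,5,6-trimethyl-2-oxo-1,2,3,4,4a,5,6,7-octahydronaphthalen-1-yl]methyl 3-[4-(tert-butyldimethylsilyloxy)phenyl]propanoate
Conditions: (R)-o-tolyl-CBS oxazaborolidine/Tf2NH (20 mol %), 10 (3 equiv), CH2Cl2, −78 → −40 °C
Reagents that add atoms: none
Why: Diels–Alder reaction under chiral oxazaborolidinium catalysis, in which the 2-ethoxy group and the ring substituent direct C7 to the β-carbon and C4a to the α-carbon of the bound enal, suprafacial addition to the E-alkene fixes the two methyl groups cis, and the catalyst (s-trans enal held by a formyl C–H···O contact, one face shielded by a phenyl group) makes the diene add to the Cα-si/Cβ-re face to give 5R,6S whatever the diene face, so both C4a epimers are usable.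

Step 7
Reactants: 11 [(1S,4aRS,5R,6S)-8-ethoxy-5-formyl-1,5,6-trimethyl-2-oxo-1,2,3,4,4a,5,6,7-octahydronaphthalen-1-yl]methyl 3-[4-(tert-butyldimethylsilyloxy)phenyl]propanoate
Product: 12 [(1S,4aRS,5R,6S)-5-ethenyl-8-ethoxy-1,5,6-trimethyl-2-oxo-1,2,3,4,4a,5,6,7-octahydronaphthalen-1-yl]methyl 3-[4-(tert-butyldimethylsilyloxy)phenyl]propanoate
Conditions: Ph3PCH3Br, NaN(SiMe3)2 (1.2 equiv ylide), THF, −78 → 0 °C
Reagents that add atoms: methyltriphenylphosphonium bromide, C[P+](c1ccccc1)(c1ccccc1)c1ccccc1.[Br-]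
Why: Wittig methylenation, where the aldehyde reacts far faster than the ketone beside the quaternary C1 and, having no α-hydrogen, cannot epimerise.

Step 8
Reactants: 12 [(1S,4aRS,5R,6S)-5-ethenyl-8-ethoxy-1,5,6-trimethyl-2-oxo-1,2,3,4,4a,5,6,7-octahydronaphthalen-1-yl]methyl 3-[4-(tert-butyldimethylsilyloxy)phenyl]propanoate
Product: 13 [(1S,5R,6S)-5-ethenyl-1,5,6-trimethyl-2,8-dioxo-1,2,3,4,5,6,7,8-octahydronaphthalen-1-yl]methyl 3-[4-(tert-butyldimethylsilyloxy)phenyl]propanoate
Conditions: DDQ (1.2 equiv), CH2Cl2/pH 7 buffer, 0 °C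
Reagents that add atoms: water, O
Why: Dehydrogenation of the enol ether by hydride abstraction, where C4a–H is the only allylic hydrogen whose loss gives an oxygen-stabilised cation and hydrolysis of that oxocarbenium ion gives the C4a=C8a enone, so both C4a epimers converge; the quaternary C1 rules out the other regiochemistry.

Step 9
Reactants: 13 [(1S,5R,6S)-5-ethenyl-1,5,6-trimethyl-2,8-dioxo-1,2,3,4,5,6,7,8-octahydronaphthalen-1-yl]methyl 3-[4-(tert-butyldimethylsilyloxy)phenyl]propanoate
Product: 14 [(1S,5R,6S,8S)-5-ethenyl-8-hydroxy-1,5,6-trimethyl-2-oxo-1,2,3,4,5,6,7,8-octahydronaphthalen-1-yl]methyl 3-[4-(tert-butyldimethylsilyloxy)phenyl]propanoate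
Conditions: (R)-Me-CBS (20 mol %), catecholborane (1.5 equiv), toluene, −78 °C
Reagents that add atoms: none
Why: Corey–Bakshi–Shibata reduction, in which the catalyst treats the alkenyl flank (C8a) as the large group and C7H2 as the small one and delivers hydride to the face syn to the C6 methyl group, giving the 8S alcohol (trans to that methyl); the conjugated ketone is expected to react at −78 °C in preference to the ketone beside the quaternary C1.

Step 10
Reactants: 14 [(1S,5R,6S,8S)-5-ethenyl-8-hydroxy-1,5,6-trimethyl-2-oxo-1,2,3,4,5,6,7,8-octahydronaphthalen-1-yl]methyl 3-[4-(tert-butyldimethylsilyloxy)phenyl]propanoate; 15 4-bromofuran-2(5H)-one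
Product: 18 [(1S,5R,6S,8S)-8-hydroxy-1,5,6-trimethyl-2-oxo-5-[2-(5-oxo-2,5-dihydrofuran-3-yl)ethyl]-1,2,3,4,5,6,7,8-octahydronaphthalen-1-yl]methyl 3-(4-hydroxyphenyl)propanoate, via B-alkyl-9-BBN borane 16 (not isolated), via aryl silyl ether of the target 17 (not isolated)
Conditions: 9-BBN (3 equiv), THF, rt; then 15, Pd(dppf)Cl2 (10 mol %), AsPh3, Cs2CO3, DMF/H2O, rt → 40 °C
Reagents that add atoms: none
Why: Anti-Markovnikov hydroboration of the only accessible alkene (the tetrasubstituted ring alkene is inert and the hindered ketone slow) and B-alkyl Suzuki–Miyaura coupling with the β-bromobutenolide, with the aqueous Cs2CO3/DMF medium also cleaving the aryl silyl ether in the same pot; no stereocentre is touched.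

**Compound list**
1 | 2-methylcyclohexane-1,3-dione | CC1C(=O)CCCC1=O | starting material
2 | 2-methyl-3-oxocyclohex-1-en-1-yl trifluoromethanesulfonate | CC1=C(OS(=O)(=O)C(F)(F)F)CCCC1=O | intermediate
3 | tributyl(1-ethoxyethenyl)stannane | CCCC[Sn](CCCC)(CCCC)C(=C)OCC | starting material
4 | 3-(1-ethoxyethenyl)-2-methylcyclohex-2-en-1-one | CCOC(=C)C1=C(C)C(=O)CCC1 | intermediate
5 | (2S)-3-(1-ethoxyethenyl)-2-(hydroxymethyl)-2-methylcyclohex-3-en-1-one | CCOC(=C)C1=CCCC(=O)[C@]1(C)CO | intermediate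
6 | 3-(4-hydroxyphenyl)propanoic acid (phloretic acid) | OC(=O)CCc1ccc(O)cc1 | starting material
7 | tert-butyldimethylsilyl 3-[4-(tert-butyldimethylsilyloxy)phenyl]propanoate (not isolated) | CC(C)(C)[Si](C)(C)OC(=O)CCc1ccc(O[Si](C)(C)C(C)(C)C)cc1 | intermediate
8 | 3-[4-(tert-butyldimethylsilyloxy)phenyl]propanoic acid | OC(=O)CCc1ccc(O[Si](C)(C)C(C)(C)C)cc1 | intermediate
9 | [(1S)-2-(1-ethoxyethenyl)-1-methyl-6-oxocyclohex-2-en-1-yl]methyl 3-[4-(tert-butyldimethylsilyloxy)phenyl]propanoate | CCOC(=C)C1=CCCC(=O)[C@]1(C)COC(=O)CCc1ccc(O[Si](C)(C)C(C)(C)C)cc1 | intermediate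
10 | (E)-2-methylbut-2-enal (tiglaldehyde) | C/C=C(\C)C=O | starting material
11 | [(1S,4aRS,5R,6S)-8-ethoxy-5-formyl-1,5,6-trimethyl-2-oxo-1,2,3,4,4a,5,6,7-octahydronaphthalen-1-yl]methyl 3-[4-(tert-butyldimethylsilyloxy)phenyl]propanoate (both C4a epimers, centre left open) | C[C@H]1CC(OCC)=C2C(CCC(=O)[C@]2(C)COC(=O)CCc3ccc(O[Si](C)(C)C(C)(C)C)cc3)[C@]1(C)C=O | intermediate
12 | [(1S,4aRS,5R,6S)-5-ethenyl-8-ethoxy-1,5,6-trimethyl-2-oxo-1,2,3,4,4a,5,6,7-octahydronaphthalen-1-yl]methyl 3-[4-(tert-butyldimethylsilyloxy)phenyl]propanoate (both C4a epimers, centre left open) | C[C@H]1CC(OCC)=C2C(CCC(=O)[C@]2(C)COC(=O)CCc3ccc(O[Si](C)(C)C(C)(C)C)cc3)[C@]1(C)C=C | intermediate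
13 | [(1S,5R,6S)-5-ethenyl-1,5,6-trimethyl-2,8-dioxo-1,2,3,4,5,6,7,8-octahydronaphthalen-1-yl]methyl 3-[4-(tert-butyldimethylsilyloxy)phenyl]propanoate | C[C@H]1CC(=O)C2=C(CCC(=O)[C@]2(C)COC(=O)CCc3ccc(O[Si](C)(C)C(C)(C)C)cc3)[C@]1(C)C=C | intermediate
14 | [(1S,5R,6S,8S)-5-ethenyl-8-hydroxy-1,5,6-trimethyl-2-oxo-1,2,3,4,5,6,7,8-octahydronaphthalen-1-yl]methyl 3-[4-(tert-butyldimethylsilyloxy)phenyl]propanoate | C[C@H]1C[C@H](O)C2=C(CCC(=O)[C@]2(C)COC(=O)CCc3ccc(O[Si](C)(C)C(C)(C)C)cc3)[C@]1(C)C=C | intermediate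
15 | 4-bromofuran-2(5H)-one | BrC1=CC(=O)OC1 | starting material
16 | [(1S,5R,6S,8S)-8-(9-borabicyclo[3.3.1]nonan-9-yloxy)-5-[2-(9-borabicyclo[3.3.1]nonan-9-yl)ethyl]-1,5,6-trimethyl-2-oxo-1,2,3,4,5,6,7,8-octahydronaphthalen-1-yl]methyl 3-[4-(tert-butyldimethylsilyloxy)phenyl]propanoate (not isolated) | C[C@H]1C[C@H](OB4C5CCCC4CCC5)C2=C(CCC(=O)[C@]2(C)COC(=O)CCc3ccc(O[Si](C)(C)C(C)(C)C)cc3)[C@]1(C)CCB6C7CCCC6CCC7 | intermediate
17 | [(1S,5R,6S,8S)-8-hydroxy-1,5,6-trimethyl-2-oxo-5-[2-(5-oxo-2,5-dihydrofuran-3-yl)ethyl]-1,2,3,4,5,6,7,8-octahydronaphthalen-1-yl]methyl 3-[4-(tert-butyldimethylsilyloxy)phenyl]propanoate (not isolated) | C[C@H]1C[C@H](O)C2=C(CCC(=O)[C@]2(C)COC(=O)CCc3ccc(O[Si](C)(C)C(C)(C)C)cc3)[C@]1(C)CCC1=CC(=O)OC1 | intermediate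
18 | [(1S,5R,6S,8S)-8-hydroxy-1,5,6-trimethyl-2-oxo-5-[2-(5-oxo-2,5-dihydrofuran-3-yl)ethyl]-1,2,3,4,5,6,7,8-octahydronaphthalen-1-yl]methyl 3-(4-hydroxyphenyl)propanoate (CNP0301014.1) | C[C@H]1C[C@H](O)C2=C(CCC(=O)[C@]2(C)COC(=O)CCc2ccc(O)cc2)[C@]1(C)CCC1=CC(=O)OC1 | target

**Step count:** 10 steps in total; longest linear sequence 9 steps (steps 1–3 and 5–10; step 4 is a one-step side branch).

**Three steps most likely to fail**

Step 3 (the new reaction). The risks are hydroxymethylation at the α′- or γ-carbon instead of the α-carbon, low enantioselectivity, and erosion by retro-aldol reaction. The fallback uses known chemistry, sets out from 4 and returns at 5. Dienone 4 is converted into its thermodynamic dienolate with KOt-Bu in THF/t-BuOH and trapped at the α-carbon with monomeric formaldehyde (classical deconjugative α-alkylation, no asymmetric induction) to give racemic 3-(1-ethoxyethenyl)-2-(hydroxymethyl)-2-methylcyclohex-3-en-1-one F1. Lipase-catalysed kinetic resolution (Amano lipase PS, vinyl acetate, MTBE) then acetylates the R enantiomer to [(1R)-2-(1-ethoxyethenyl)-1-methyl-6-oxocyclohex-2-en-1-yl]methyl acetate F2 and leaves (S)-5, which re-enters at step 5 at the cost of at most 50 % yield.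

Step 6 (cycloaddition between a hindered ring diene terminus and an α,β-disubstituted enal, with the Lewis-basic ketone and ester of 9 competing for the catalyst). The fallback sets out from 9 and 10 and returns at 11. It gives up catalyst control of the dienophile face: the cycloaddition is driven with achiral Me2AlCl (CH2Cl2, −78 °C) or at 12 kbar without promoter. Because C1 is already S, the product is 11 together with the separable diastereomer [(1S,4aRS,5S,6R)-8-ethoxy-5-formyl-1,5,6-trimethyl-2-oxo-1,2,3,4,4a,5,6,7-octahydronaphthalen-1-yl]methyl 3-[4-(tert-butyldimethylsilyloxy)phenyl]propanoate F3. Chromatography removes F3 and 11 continues into step 7.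

Step 9 (the reagent must override the substrate's preference for axial hydride attack and must leave the C2 ketone alone). The fallback sets out from 13 and returns at 14. Luche reduction (NaBH4, CeCl3·7H2O, MeOH, −78 °C) is used for its preference for conjugated over hindered saturated ketones. The small hydride is expected to attack axially and give mainly the 8R epimer [(1S,5R,6S,8R)-5-ethenyl-8-hydroxy-1,5,6-trimethyl-2-oxo-1,2,3,4,5,6,7,8-octahydronaphthalen-1-yl]methyl 3-[4-(tert-butyldimethylsilyloxy)phenyl]propanoate F4. Mitsunobu inversion with chloroacetic acid (PPh3, DIAD, THF) gives the 8S chloroacetate [(1S,5R,6S,8S)-8-(2-chloroacetoxy)-5-ethenyl-1,5,6-trimethyl-2-oxo-1,2,3,4,5,6,7,8-octahydronaphthalen-1-yl]methyl 3-[4-(tert-butyldimethylsilyloxy)phenyl]propanoate F5. Thiourea/NaHCO3 in EtOH then removes the chloroacetyl group without touching the neopentyl ester and gives 14.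

**Further compounds**
F1 | step 3 | racemic 3-(1-ethoxyethenyl)-2-(hydroxymethyl)-2-methylcyclohex-3-en-1-one | CCOC(=C)C1=CCCC(=O)C1(C)CO
F2 | step 3 | [(1R)-2-(1-ethoxyethenyl)-1-methyl-6-oxocyclohex-2-en-1-yl]methyl acetate | CCOC(=C)C1=CCCC(=O)[C@@]1(C)COC(C)=O
F3 | step 6 | [(1S,4aRS,5S,6R)-8-ethoxy-5-formyl-1,5,6-trimethyl-2-oxo-1,2,3,4,4a,5,6,7-octahydronaphthalen-1-yl]methyl 3-[4-(tert-butyldimethylsilyloxy)phenyl]propanoate | C[C@@H]1CC(OCC)=C2C(CCC(=O)[C@]2(C)COC(=O)CCc3ccc(O[Si](C)(C)C(C)(C)C)cc3)[C@@]1(C)C=O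
F4 | step 9 | [(1S,5R,6S,8R)-5-ethenyl-8-hydroxy-1,5,6-trimethyl-2-oxo-1,2,3,4,5,6,7,8-octahydronaphthalen-1-yl]methyl 3-[4-(tert-butyldimethylsilyloxy)phenyl]propanoate | C[C@H]1C[C@@H](O)C2=C(CCC(=O)[C@]2(C)COC(=O)CCc3ccc(O[Si](C)(C)C(C)(C)C)cc3)[C@]1(C)C=C
F5 | step 9 | [(1S,5R,6S,8S)-8-(2-chloroacetoxy)-5-ethenyl-1,5,6-trimethyl-2-oxo-1,2,3,4,5,6,7,8-octahydronaphthalen-1-yl]methyl 3-[4-(tert-butyldimethylsilyloxy)phenyl]propanoate | C[C@H]1C[C@H](OC(=O)CCl)C2=C(CCC(=O)[C@]2(C)COC(=O)CCc3ccc(O[Si](C)(C)C(C)(C)C)cc3)[C@]1(C)C=C
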